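**Plan**

- Retrosynthesis: the two aryl acetates and the acetonide are removed first. The side chain is then cut from the phthalide at C1'–C2' (benzylic zinc plus alkenyl iodide). C3'–CH3 and C3'–C4' lead back to a terminal alkyne and a homoallylic iodide. C7'–C8' and C7'–CH3 are cut together with the ring C–O bond of 2,3-dihydrofuran.
- Enabling feature: the E-trisubstituted C6'=C7' olefin carries a methyl group and the C8'–C11' diol arm on C7', and the two-carbon spacer C5'–C4' on C6'. It is the ring-opened form of a 2,3-dihydrofuran ring metalated at the vinylic carbon next to oxygen (that carbon becomes C7', the ring oxygen becomes the C4' oxygen).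
- Forward: the chiral C8'–C11' iodide is made from a hydroxylactone. The cuprate rearrangement joins it to C4'–C7' and adds the C7' methyl. The chain is then extended by an acetylide, methylaluminated and iodinated. The phthalide lactone ring (the only ring made, by hydroxymethylation–lactonisation of a benzoic acid) is joined last by Negishi coupling, and two deprotections finish the route.
- Stereochemistry: C10' (S) comes unchanged from (S)-3-hydroxydihydrofuran-2(3H)-one. E at C6'=C7' comes from the ring-enforced anti migration and retentive methylation. E at C2'=C3' comes from syn carboalumination and retentive iodination and coupling.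

Key step: step 6

Remark: side-chain locants C1'–C11' run from the benzylic carbon to the tertiary carbinol carbon; a lithium dialkylcuprate passes on only one of its two alkyl groups, so the chiral iodide is used in twofold amount in the key step.

**Route**

Step 1
Reactants: 1 (S)-3-hydroxydihydrofuran-2(3H)-one
Product: 2 (S)-4-methylpentane-1,3,4-triol
Conditions: MeMgBr (4.5 equiv), THF, 0 °C → rt; H2O
Reagents that add atoms: methylmagnesium bromide, C[Mg]Br
Why: Twofold Grignard addition to the lactone carbonyl, after deprotonation of the hydroxyl by the first equivalent, should give the tertiary carbinol, and the carbinol stereocentre sits as a magnesium alkoxide and is not enolised, so the S configuration of 1 is carried into 2.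

Step 2
Reactants: 2 (S)-4-methylpentane-1,3,4-triol
Product: 3 (S)-5-[(tert-butyldiphenylsilyl)oxy]-2-methylpentane-2,3-diol
Conditions: TBDPSCl (1.05 equiv), imidazole, DMF, 0 °C
Reagents that add atoms: tert-butyl(chloro)diphenylsilane, CC(C)(C)[Si](Cl)(c1ccccc1)c1ccccc1
Why: Silyl ether formation with the bulky chlorosilane is expected to take only the primary hydroxyl, which is far less hindered than the secondary and tertiary ones.

Step 3
Reactants: 3 (S)-5-[(tert-butyldiphenylsilyl)oxy]-2-methylpentane-2,3-diol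
Product: 4 (S)-tert-butyldiphenyl[2-(2,2,5,5-tetramethyl-1,3-dioxolan-4-yl)ethoxy]silane
Conditions: 2,2-dimethoxypropane, PPTS (cat.), CH2Cl2, rt
Reagents that add atoms: 2,2-dimethoxypropane, COC(C)(C)OC
Why: Acid-catalysed transketalisation (acetonide formation) can engage only the vicinal secondary and tertiary hydroxyls now that the primary one is blocked, so the five-membered dioxolane should form without a competing 1,3-dioxane.

Step 4
Reactants: 4 (S)-tert-butyldiphenyl[2-(2,2,5,5-tetramethyl-1,3-dioxolan-4-yl)ethoxy]silane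
Product: 5 (S)-2-(2,2,5,5-tetramethyl-1,3-dioxolan-4-yl)ethan-1-ol
Conditions: TBAF, THF, 0 °C → rt
Reagents that add atoms: none
Why: Fluoride-induced desilylation cleaves the Si–O bond selectively, the ketal being inert to fluoride and to the mildly basic medium.

Step 5
Reactants: 5 (S)-2-(2,2,5,5-tetramethyl-1,3-dioxolan-4-yl)ethan-1-ol
Product: 6 (S)-4-(2-iodoethyl)-2,2,5,5-tetramethyl-1,3-dioxolane
Conditions: PPh3, I2, imidazole, CH2Cl2, 0 °C → rt
Reagents that add atoms: iodine, II
Why: Appel-type iodination (Garegg–Samuelsson conditions) displaces the primary oxyphosphonium group by iodide in an SN2 reaction under imidazole-buffered conditions that the acetonide tolerates, and the stereocentre is not involved.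

Step 6
Reactants: 6 (S)-4-(2-iodoethyl)-2,2,5,5-tetramethyl-1,3-dioxolane; 7 2,3-dihydrofuran; 8 iodomethane
Product: 14 (E)-4-methyl-6-[(S)-2,2,5,5-tetramethyl-1,3-dioxolan-4-yl]hex-3-en-1-ol, via alkyllithium 9 (not isolated), via lithium dialkylcuprate 10 (not isolated), via 5-lithio-2,3-dihydrofuran 11 (not isolated), via cuprate ate complex 12 (not isolated), via alkenylcuprate alkoxide 13 (not isolated)
Conditions: 6 (2.2 equiv), t-BuLi (4.4 equiv), Et2O–pentane, −78 °C; CuBr·SMe2 (1.1 equiv), Me2S, −78 → −40 °C; 11 [from 7 (1.0 equiv), t-BuLi (1.0 equiv), THF, −78 → 0 °C], −78 °C → rt; 8 (5 equiv), 0 °C → rt; H2O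
Reagents that add atoms: none
Why: Iodine–lithium exchange on 6 gives alkyllithium 9, two equivalents of which form the lithium dialkylcuprate 10 with CuBr·SMe2, and 5-lithio-2,3-dihydrofuran 11 (from 7 by deprotonation at the vinylic carbon next to oxygen) adds to the monovalent copper centre to give ate complex 12. On warming, one alkyl group shifts from copper to the metalated carbon anti to the ring C–O bond, which breaks; this 1,2-metallate rearrangement, known for copper ate complexes of alpha-lithiated cyclic enol ethers and akin to the 1,2-shift of boronate complexes, forms C7'–C8' with inversion at the alkenyl carbon and leaves copper cis to the lithium alkoxide arm in 13. Iodomethane 8 then alkylates the alkenyl–copper bond with retention and forms C7'–CH3. No ring is closed (the dihydrofuran ring is opened and its oxygen becomes the C4' hydroxyl) and no stereocentre is created; C10' is separated from the migrating carbon C8' by C9' and is not touched. The selectivity needed is the E geometry of C6'=C7', and it is secured by the ring itself, which holds the oxygen cis to C5' so that the anti migration must place C8' trans to C5' and the methyl group cis to it.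

Step 7
Reactants: 14 (E)-4-methyl-6-[(S)-2,2,5,5-tetramethyl-1,3-dioxolan-4-yl]hex-3-en-1-ol
Product: 15 (S)-4-[(E)-6-iodo-3-methylhex-3-en-1-yl]-2,2,5,5-tetramethyl-1,3-dioxolane
Conditions: PPh3, I2, imidazole, CH2Cl2, 0 °C → rt
Reagents that add atoms: iodine, II
Why: The same Appel-type iodination converts the primary homoallylic alcohol into the iodide without touching the trisubstituted olefin or the ketal.

Step 8
Reactants: 15 (S)-4-[(E)-6-iodo-3-methylhex-3-en-1-yl]-2,2,5,5-tetramethyl-1,3-dioxolane
Product: 16 (S)-2,2,5,5-tetramethyl-4-[(E)-3-methyloct-3-en-7-yn-1-yl]-1,3-dioxolane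
Conditions: LiC≡CH·H2NCH2CH2NH2 (2 equiv), DMSO–THF, 5 °C → rt
Reagents that add atoms: lithium acetylide–ethylenediamine complex, [Li]C#C.NCCN
Why: SN2 alkylation of the acetylide by the primary iodide in a dipolar aprotic solvent should give the terminal 1,5-enyne, substitution being favoured over E2 elimination by the unhindered primary centre and the low temperature.

Step 9
Reactants: 16 (S)-2,2,5,5-tetramethyl-4-[(E)-3-methyloct-3-en-7-yn-1-yl]-1,3-dioxolane
Product: 18 (S)-4-[(3E,7E)-8-iodo-3,7-dimethylocta-3,7-dien-1-yl]-2,2,5,5-tetramethyl-1,3-dioxolane, via alkenylalane 17 (not isolated)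
Conditions: Me3Al (3 equiv), Cp2ZrCl2 (0.2 equiv), H2O (1.5 equiv), CH2Cl2, −23 °C; then I2, THF, −23 → 0 °C
Reagents that add atoms: trimethylaluminium, C[Al](C)C; iodine, II
Why: Zirconium-catalysed carboalumination adds methyl and aluminium syn across the terminal alkyne with methyl on the internal carbon, and iodinolysis of the alkenyl–aluminium bond with retention should give the E alkenyl iodide, while the trisubstituted C6'=C7' olefin does not react and the short, cold, water-accelerated protocol keeps Me3Al from opening the ketal.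

Step 10
Reactants: 19 3,5-dimethoxy-4-methylbenzoic acid
Product: 20 4,6-dimethoxy-5-methylisobenzofuran-1(3H)-one
Conditions: 37% aq HCHO, conc. HCl, AcOH, 90 °C
Reagents that add atoms: formaldehyde, C=O
Why: Acid-mediated hydroxymethylation (Blanc-type electrophilic aromatic substitution) should occur at one of the two equivalent free ring positions, each ortho and para to a methoxy group, and the benzylic alcohol or chloride so formed lactonises onto the neighbouring carboxyl to close the five-membered phthalide ring.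

Step 11
Reactants: 20 4,6-dimethoxy-5-methylisobenzofuran-1(3H)-one
Product: 21 4,6-dihydroxy-5-methylisobenzofuran-1(3H)-one
Conditions: BBr3 (3 equiv), CH2Cl2, −78 °C → rt; H2O
Reagents that add atoms: none
Why: Lewis acid cleavage of the aryl methyl ethers by BBr3 should free both phenols, while the phthalide lactone survives at or below room temperature.

Step 12
Reactants: 21 4,6-dihydroxy-5-methylisobenzofuran-1(3H)-one
Product: 22 5-methyl-1-oxo-1,3-dihydroisobenzofuran-4,6-diyl diacetate
Conditions: Ac2O, pyridine, DMAP (cat.), CH2Cl2, 0 °C → rt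
Reagents that add atoms: acetic anhydride, CC(=O)OC(C)=O
Why: Acylation of both phenols gives acetates that deactivate the ring toward electrophilic bromination in the next step, are inert to organozinc reagents and come off later under mild base.

Step 13
Reactants: 22 5-methyl-1-oxo-1,3-dihydroisobenzofuran-4,6-diyl diacetate
Product: 23 5-(bromomethyl)-1-oxo-1,3-dihydroisobenzofuran-4,6-diyl diacetate
Conditions: NBS (1.0 equiv), AIBN (cat.), PhCF3, 80 °C
Reagents that add atoms: N-bromosuccinimide, O=C1CCC(=O)N1Br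
Why: Wohl–Ziegler radical bromination should take place at the aryl methyl group, because the two acetoxy groups make the ring too electron-poor for electrophilic ring bromination and the competing hydrogens of the lactone methylene are deactivated toward the electrophilic bromine atom by the adjacent acyloxy oxygen, while one equivalent of NBS and incomplete conversion limit dibromination.

Step 14
Reactants: 23 5-(bromomethyl)-1-oxo-1,3-dihydroisobenzofuran-4,6-diyl diacetate; 18 (S)-4-[(3E,7E)-8-iodo-3,7-dimethylocta-3,7-dien-1-yl]-2,2,5,5-tetramethyl-1,3-dioxolane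
Product: 25 5-{(2E,6E)-3,7-dimethyl-9-[(S)-2,2,5,5-tetramethyl-1,3-dioxolan-4-yl]nona-2,6-dien-1-yl}-1-oxo-1,3-dihydroisobenzofuran-4,6-diyl diacetate, via benzylic zinc bromide 24 (not isolated)
Conditions: 23 (1.5 equiv), Zn dust (activated), LiCl, THF, 0 °C; then 18 (1.0 equiv), Pd(PPh3)4 (5 mol%), THF, rt → 40 °C
Reagents that add atoms: none
Why: Negishi cross-coupling, in which zinc inserts into the benzylic C–Br bond to give 24 (acetates and lactone are tolerated by organozinc reagents), the zerovalent palladium complex Pd(PPh3)4 adds oxidatively to the alkenyl iodide with retention, and transmetalation and reductive elimination form C1'–C2' at an sp2 carbon, so the E geometry of C2'=C3' is kept and no allylic transposition is possible.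

Step 15
Reactants: 25 5-{(2E,6E)-3,7-dimethyl-9-[(S)-2,2,5,5-tetramethyl-1,3-dioxolan-4-yl]nona-2,6-dien-1-yl}-1-oxo-1,3-dihydroisobenzofuran-4,6-diyl diacetate
Product: 26 5-[(2E,6E,10S)-10,11-dihydroxy-3,7,11-trimethyldodeca-2,6-dien-1-yl]-1-oxo-1,3-dihydroisobenzofuran-4,6-diyl diacetate
Conditions: AcOH–H2O (4:1), 45 °C
Reagents that add atoms: none
Why: Acid-catalysed ketal hydrolysis should release the 10',11'-diol while the phenols are still acetylated, so that no free phenol can add to the C2'=C3' olefin to form a chroman, and aqueous acetic acid is too weak to protonate the trisubstituted olefins or to cleave the aryl acetates.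

Step 16
Reactants: 26 5-[(2E,6E,10S)-10,11-dihydroxy-3,7,11-trimethyldodeca-2,6-dien-1-yl]-1-oxo-1,3-dihydroisobenzofuran-4,6-diyl diacetate
Product: 27 5-[(2E,6E,10S)-10,11-dihydroxy-3,7,11-trimethyldodeca-2,6-dien-1-yl]-4,6-dihydroxyisobenzofuran-1(3H)-one
Conditions: K2CO3 (0.3 equiv), MeOH, 0 °C, argon
Reagents that add atoms: none
Why: Base-catalysed transesterification with methanol removes the two aryl acetates under conditions that leave the lactone, the olefins, the diol and the C10' stereocentre untouched, giving the target.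

**Compound list**

1 | (S)-3-hydroxydihydrofuran-2(3H)-one | O[C@H]1CCOC1=O | starting material
2 | (S)-4-methylpentane-1,3,4-triol | OCC[C@H](O)C(C)(C)O | intermediate
3 | (S)-5-[(tert-butyldiphenylsilyl)oxy]-2-methylpentane-2,3-diol | CC(C)(C)[Si](c1ccccc1)(c1ccccc1)OCC[C@H](O)C(C)(C)O | intermediate
4 | (S)-tert-butyldiphenyl[2-(2,2,5,5-tetramethyl-1,3-dioxolan-4-yl)ethoxy]silane | CC(C)(C)[Si](c1ccccc1)(c1ccccc1)OCC[C@@H]1OC(C)(C)OC1(C)C | intermediate
5 | (S)-2-(2,2,5,5-tetramethyl-1,3-dioxolan-4-yl)ethan-1-ol | OCC[C@@H]1OC(C)(C)OC1(C)C | intermediate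
6 | (S)-4-(2-iodoethyl)-2,2,5,5-tetramethyl-1,3-dioxolane | ICC[C@@H]1OC(C)(C)OC1(C)C | intermediate
7 | 2,3-dihydrofuran | C1=COCC1 | starting material
8 | iodomethane | CI | starting material
9 | {2-[(S)-2,2,5,5-tetramethyl-1,3-dioxolan-4-yl]ethyl}lithium | [Li]CC[C@@H]1OC(C)(C)OC1(C)C | intermediate
10 | lithium bis{2-[(S)-2,2,5,5-tetramethyl-1,3-dioxolan-4-yl]ethyl}cuprate | [Li+].[Cu-](CC[C@@H]1OC(C)(C)OC1(C)C)CC[C@@H]1OC(C)(C)OC1(C)C | intermediate
11 | (4,5-dihydrofuran-2-yl)lithium (5-lithio-2,3-dihydrofuran) | [Li]C1=CCCO1 | intermediate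
12 | dilithium (4,5-dihydrofuran-2-yl)bis{2-[(S)-2,2,5,5-tetramethyl-1,3-dioxolan-4-yl]ethyl}cuprate | [Li+].[Li+].[Cu-2](C1=CCCO1)(CC[C@@H]1OC(C)(C)OC1(C)C)CC[C@@H]1OC(C)(C)OC1(C)C | intermediate
13 | dilithium [(Z)-4-oxido-1-{2-[(S)-2,2,5,5-tetramethyl-1,3-dioxolan-4-yl]ethyl}but-1-en-1-yl]{2-[(S)-2,2,5,5-tetramethyl-1,3-dioxolan-4-yl]ethyl}cuprate (copper cis to the oxidoethyl arm) | [Li+].[Li+].[O-]CC/C=C(\[Cu-]CC[C@@H]1OC(C)(C)OC1(C)C)CC[C@@H]1OC(C)(C)OC1(C)C | intermediate
14 | (E)-4-methyl-6-[(S)-2,2,5,5-tetramethyl-1,3-dioxolan-4-yl]hex-3-en-1-ol | OCC/C=C(\C)CC[C@@H]1OC(C)(C)OC1(C)C | intermediate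
15 | (S)-4-[(E)-6-iodo-3-methylhex-3-en-1-yl]-2,2,5,5-tetramethyl-1,3-dioxolane | ICC/C=C(\C)CC[C@@H]1OC(C)(C)OC1(C)C | intermediate
16 | (S)-2,2,5,5-tetramethyl-4-[(E)-3-methyloct-3-en-7-yn-1-yl]-1,3-dioxolane | C#CCC/C=C(\C)CC[C@@H]1OC(C)(C)OC1(C)C | intermediate
17 | dimethyl{(1E,5E)-2,6-dimethyl-8-[(S)-2,2,5,5-tetramethyl-1,3-dioxolan-4-yl]octa-1,5-dien-1-yl}alane | C[Al](C)/C=C(\C)CC/C=C(\C)CC[C@@H]1OC(C)(C)OC1(C)C | intermediate
18 | (S)-4-[(3E,7E)-8-iodo-3,7-dimethylocta-3,7-dien-1-yl]-2,2,5,5-tetramethyl-1,3-dioxolane | I/C=C(\C)CC/C=C(\C)CC[C@@H]1OC(C)(C)OC1(C)C | intermediate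
19 | 3,5-dimethoxy-4-methylbenzoic acid | COc1cc(C(=O)O)cc(OC)c1C | starting material
20 | 4,6-dimethoxy-5-methylisobenzofuran-1(3H)-one | Cc1c(OC)cc2c(c1OC)COC2=O | intermediate
21 | 4,6-dihydroxy-5-methylisobenzofuran-1(3H)-one | Cc1c(O)cc2c(c1O)COC2=O | intermediate
22 | 5-methyl-1-oxo-1,3-dihydroisobenzofuran-4,6-diyl diacetate | Cc1c(OC(C)=O)cc2c(c1OC(C)=O)COC2=O | intermediate
23 | 5-(bromomethyl)-1-oxo-1,3-dihydroisobenzofuran-4,6-diyl diacetate | BrCc1c(OC(C)=O)cc2c(c1OC(C)=O)COC2=O | intermediate
24 | {[4,6-bis(acetyloxy)-1-oxo-1,3-dihydroisobenzofuran-5-yl]methyl}zinc bromide | Br[Zn]Cc1c(OC(C)=O)cc2c(c1OC(C)=O)COC2=O | intermediate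
25 | 5-{(2E,6E)-3,7-dimethyl-9-[(S)-2,2,5,5-tetramethyl-1,3-dioxolan-4-yl]nona-2,6-dien-1-yl}-1-oxo-1,3-dihydroisobenzofuran-4,6-diyl diacetate | C/C(=C\Cc1c(OC(C)=O)cc2c(c1OC(C)=O)COC2=O)CC/C=C(\C)CC[C@@H]1OC(C)(C)OC1(C)C | intermediate
26 | 5-[(2E,6E,10S)-10,11-dihydroxy-3,7,11-trimethyldodeca-2,6-dien-1-yl]-1-oxo-1,3-dihydroisobenzofuran-4,6-diyl diacetate | C/C(=C\Cc1c(OC(C)=O)cc2c(c1OC(C)=O)COC2=O)CC/C=C(\C)CC[C@H](O)C(C)(C)O | intermediate
27 | 5-[(2E,6E,10S)-10,11-dihydroxy-3,7,11-trimethyldodeca-2,6-dien-1-yl]-4,6-dihydroxyisobenzofuran-1(3H)-one | C/C(=C\Cc1c(O)cc2c(c1O)COC2=O)CC/C=C(\C)CC[C@H](O)C(C)(C)O | target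

**Step count**

Total: 16 steps. Longest linear sequence: 12 steps (steps 1–9 and 14–16, from 1); the arene branch (steps 10–13) joins at step 14.

**Steps most likely to fail**

Step 6. The dialkylcuprate may decompose before the migration sets in, the migration may stay incomplete, or protonation of the alkenyl–copper bond may outrun its methylation, which would leave the olefin without the C7' methyl group. The fallback sets out from 6 and 7 and comes back at 14. Compound 7 is lithiated to 11 as before, and 11 is alkylated with iodide 6 (THF, −30 °C → rt, no copper) to give the 5-alkyl-2,3-dihydrofuran (S)-4-[2-(4,5-dihydrofuran-2-yl)ethyl]-2,2,5,5-tetramethyl-1,3-dioxolane F1. Nickel-catalysed ring-opening cross-coupling of F1 with MeMgBr (NiCl2(PPh3)2, toluene, reflux) then replaces the ring oxygen by methyl with retention at the alkenyl carbon, which again places the methyl group cis to the hydroxyethyl arm and gives 14. Here C7'–C8' is made by plain alkylation and C7'–CH3 by C–O activation, so no alkyl transfer from copper is needed.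

Step 13. Hydrogen abstraction at the lactone methylene C3 may compete with abstraction at the aryl methyl group, and the benzylic bromide may be brominated a second time. The fallback gives up the benzylic halide and makes the aryl–C1' bond instead; it sets out from 16 and comes back at 25.
- Chain side: alkyne 16 is methylaluminated as in step 9, and alane 17 is trapped with paraformaldehyde to give the allylic alcohol (2E,6E)-3,7-dimethyl-9-[(S)-2,2,5,5-tetramethyl-1,3-dioxolan-4-yl]nona-2,6-dien-1-ol F2. Corey–Kim chlorination (NCS, Me2S, CH2Cl2, −20 → 0 °C) gives the allylic chloride (S)-4-[(3E,7E)-9-chloro-3,7-dimethylnona-3,7-dien-1-yl]-2,2,5,5-tetramethyl-1,3-dioxolane F3. Bu3SnLi (THF, −78 °C) displaces chloride to give the allylstannane tributyl{(2E,6E)-3,7-dimethyl-9-[(S)-2,2,5,5-tetramethyl-1,3-dioxolan-4-yl]nona-2,6-dien-1-yl}stannane F4.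
- Arene side: purchased 4-bromo-3,5-dimethoxybenzoic acid F5 is taken through the chemistry of steps 10–12 to 5-bromo-4,6-dimethoxyisobenzofuran-1(3H)-one F6, 5-bromo-4,6-dihydroxyisobenzofuran-1(3H)-one F7 and 5-bromo-1-oxo-1,3-dihydroisobenzofuran-4,6-diyl diacetate F8.
- Union: Stille coupling of F4 with F8 (Pd(PPh3)4, DMF, 80 °C) gives 25.

Step 14. Wurtz-type homocoupling may take over during zinc insertion, and transmetalation of the doubly ortho-substituted benzylic zinc reagent may be slow. The fallback inverts the polarity of the partners; it sets out from 18 and 23 and comes back at 25. Iodine–lithium exchange on 18 (t-BuLi, 2 equiv, Et2O, −78 °C) gives the alkenyllithium {(1E,5E)-2,6-dimethyl-8-[(S)-2,2,5,5-tetramethyl-1,3-dioxolan-4-yl]octa-1,5-dien-1-yl}lithium F9. ZnBr2 converts it into the alkenylzinc bromide {(1E,5E)-2,6-dimethyl-8-[(S)-2,2,5,5-tetramethyl-1,3-dioxolan-4-yl]octa-1,5-dien-1-yl}zinc bromide F10. Coupling of F10 with benzylic bromide 23 under Pd(PPh3)4 in THF, where oxidative addition now takes place at the benzylic C–Br bond, gives 25.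

**Further compounds**

F1 | step 6 | (S)-4-[2-(4,5-dihydrofuran-2-yl)ethyl]-2,2,5,5-tetramethyl-1,3-dioxolane | C1CC=C(CC[C@@H]2OC(C)(C)OC2(C)C)O1
F2 | step 13 | (2E,6E)-3,7-dimethyl-9-[(S)-2,2,5,5-tetramethyl-1,3-dioxolan-4-yl]nona-2,6-dien-1-ol | OC/C=C(\C)CC/C=C(\C)CC[C@@H]1OC(C)(C)OC1(C)C
F3 | step 13 | (S)-4-[(3E,7E)-9-chloro-3,7-dimethylnona-3,7-dien-1-yl]-2,2,5,5-tetramethyl-1,3-dioxolane | ClC/C=C(\C)CC/C=C(\C)CC[C@@H]1OC(C)(C)OC1(C)C
F4 | step 13 | tributyl{(2E,6E)-3,7-dimethyl-9-[(S)-2,2,5,5-tetramethyl-1,3-dioxolan-4-yl]nona-2,6-dien-1-yl}stannane | CCCC[Sn](CCCC)(CCCC)C/C=C(\C)CC/C=C(\C)CC[C@@H]1OC(C)(C)OC1(C)C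
F5 | step 13 | 4-bromo-3,5-dimethoxybenzoic acid | COc1cc(C(=O)O)cc(OC)c1Br
F6 | step 13 | 5-bromo-4,6-dimethoxyisobenzofuran-1(3H)-one | COc1cc2c(c(OC)c1Br)COC2=O
F7 | step 13 | 5-bromo-4,6-dihydroxyisobenzofuran-1(3H)-one | Oc1cc2c(c(O)c1Br)COC2=O
F8 | step 13 | 5-bromo-1-oxo-1,3-dihydroisobenzofuran-4,6-diyl diacetate | CC(=O)Oc1cc2c(c(OC(C)=O)c1Br)COC2=O
F9 | step 14 | {(1E,5E)-2,6-dimethyl-8-[(S)-2,2,5,5-tetramethyl-1,3-dioxolan-4-yl]octa-1,5-dien-1-yl}lithium | [Li]/C=C(\C)CC/C=C(\C)CC[C@@H]1OC(C)(C)OC1(C)C
F10 | step 14 | {(1E,5E)-2,6-dimethyl-8-[(S)-2,2,5,5-tetramethyl-1,3-dioxolan-4-yl]octa-1,5-dien-1-yl}zinc bromide | Br[Zn]/C=C(\C)CC/C=C(\C)CC[C@@H]1OC(C)(C)OC1(C)C
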